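The numbers in the tables are calculated for an exercise; noise was put on by code.

A small charge of solid substrate in the south-east run reached 86% target by 12.0 h, while the south run, charged with about twice as much and the very flask asked about, stood at 46%.

| flask | solid substrate | gas | remark | time |
|---|---|---|---|---|
| south | 0.037 M | 22 mM (held) | the very flask that is asked about, followed so far |  |
| south-east | 0.018 M | 22 mM (held) | run made earlier |  |
| flask | 0.037 M | 22 mM (held) |  | 30 h |

| run | time / h | target / % | dissolved substrate / % | solid substrate / % |
|---|---|---|---|---|
| south | 1.00 | 0 | 12 | 89 |
| south | 3.00 | 4 | 16 | 78 |
| south | 6.00 | 18 | 15 | 54 |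
| south | 8.00 | 30 | 15 | 42 |
| south | 12.0 | 46 | 15 | 9 |
| south-east | 2.50 | 11 | 31 | 60 |
| south-east | 5.00 | 33 | 34 | 28 |
| south-east | 8.00 | 67 | 21 | 0 |
| south-east | 10.0 | 82 | 9 | 0 |
| south-east | 12.0 | 86 | 3 | 0 |

(each reading ± 1.5 percentage points)

- solid, in amounts per volume of the solution: solid substrate
- at the start none of the solid substrate is in solution
- at the start none of the gas is in solution
- dissolved substrate means what is dissolved; the solid is not counted in it

- target at 30 h, in percent of the solid substrate charged
- concentration of dissolved substrate in solution at 8.0 h, in percent of saturation
- the change that raises the amount of target at 30 h, in percent of the solid substrate charged most ("none" if none brings more than 2 percentage points) (winter / dawn / summer / noon / none)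
- amount of target at 30 h, in percent of the solid substrate charged, after dawn

- winter: doubling the solubility of the solid substrate, all else as stated
- dawn: doubling the transfer coefficient of the gas, all else as stated
- summer: doubling the saturation concentration of gas, all else as stated
- noon: doubling the dissolution coefficient of the solid substrate, all else as stated

In the south-east run, target, dissolved and solid substrate sum to 88.0% at 8.00 h and 89.0% at 12.0 h. The missing share stops growing once solid reads 0%, though dissolved substrate still reads 21%, so this reckoning takes the loss as target meeting solid.

In the south run, dissolved substrate holds level, 16% to 15%, so it is treated as a quasi-steady state, with solid leaving at a steady amount per hour. The south run sheds 0.0727 h⁻¹ of its charge and the south-east run 0.128 h⁻¹, a ratio of 1.76 against 2.06 for the charges. Solid is then denser in proportion to the charge and stays longer in proportion, so the loss should scale with the charge squared.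

The south-east run, counting its remaining dissolved substrate as kept, loses 0.124 per share kept. Scaled to the flask this gives 0.522, the lost-to-kept number, the share of the charge lost per share kept as target. The kept fraction is one over one plus this number, 65.7%. As a test, the south run at 12.0 h already reads 0.492, with 9% solid still standing. Both runs held gas at 22 mM, so the number cannot show what gas does, and it holds no solubility or dissolution coefficient either; this reckoning therefore ranks none of the changes, and it carries 65.7% over to dawn as a bare guess.

The forecast gave 62% (56% to 69%), 52% of saturation, summer as best and 69% after dawn, saying “More gas favours target over loss.”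

The flask gives 65.8%, 46.9% of saturation at 8.0 h and 66.7% after dawn, and the best change is winter, worth 12 percentage points, against 5.7 points for noon, 4.1 points for summer and 0.9 points for dawn.

    solid substrate ⇌ dissolved substrate, rate k1*(cs1 - [dissolved substrate]) while solid is left; crystals form when [dissolved substrate] > cs1 (solubility = 12.0 mM, k = 0.350 h⁻¹)
    dissolved substrate + partner → target (k = 24.0 L mol⁻¹ h⁻¹)
    dissolved substrate + target → side product A (k = 1.50 L mol⁻¹ h⁻¹)
    gas ⇌ partner, rate k4*(csat - [partner]) (kL = 0.410 h⁻¹)
    solid substrate + target → side product B (k = 4.00 L mol⁻¹ h⁻¹)

The flask's lost-to-kept number now reads 0.520 against the reckoned 0.522, and side product B holds 26.9% at 30.0 h. A neighbouring flask, alike but charged with 0.015 M of solid substrate, takes the same scaling from the south-east run: its number is 0.0858, which keeps 92.1% as target. The simulated neighbour holds 91.7% target at 30.0 h, with side product A at 5.03% and side product B at 3.32%.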